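**Retrosynthetic overview**

- The target is a 21-membered ring in which ring A (the arene with one hydroxyl, 1,3,5-substituted) and ring B (the arene with two hydroxyls) are joined by a diaryl ether oxygen and by an unbranched (CH2)14 chain, numbered C1 (on ring A) to C14 (on ring B). The chain carries no functional group to close a ring at, so its midpoint bond C7–C8 is made by deleting sulfur from a 22-membered ring that is easy to close.
- The last two steps are hydrogenation of a C7=C8 alkene and cleavage of three aryl methyl ethers.
- Key disconnection: the C7=C8 alkene comes from Ramberg–Bäcklund contraction of the 22-membered bis(heptyl) sulfone, which comes from the thioether made from sodium sulfide and an open-chain bis(7-bromoheptyl) diaryl ether.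
- The two heptyl arms come from a twofold Wittig reaction of a diaryl ether dialdehyde with a hydroxyhexyl ylide; the dialdehyde comes from copper-catalysed coupling of the two benzaldehydes.
- Ring order: both arenes are bought; the 22-membered thia-macrocycle is closed in step 7 and contracted to the 21-membered carbocycle in step 9.

Key step: step 9

Remark on the chemistry: the target has no stereocenter. The alkenes formed in steps 4 and 9 are expected as geometric mixtures (one isomer is drawn for each), and both are hydrogenated, so no isomer needs to be separated.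

**Route**

Step 1
Reactants: 1 3-bromo-2-hydroxy-5-methoxybenzaldehyde
Product: 2 3-bromo-2,5-dimethoxybenzaldehyde
Conditions: MeI, K2CO3, DMF, rt
Reagents that add atoms: iodomethane, CI
Why: Williamson O-methylation of the phenoxide (SN2 on MeI) should be clean, since the aldehyde and the aryl bromide are inert to K2CO3 and MeI.

Step 2
Reactants: 2 3-bromo-2,5-dimethoxybenzaldehyde; 3 3-hydroxy-5-methoxybenzaldehyde
Product: 4 3-(3-formyl-5-methoxyphenoxy)-2,5-dimethoxybenzaldehyde
Conditions: CuI (10 mol %), picolinic acid (20 mol %), K3PO4, DMSO, 90–100 °C, Ar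
Reagents that add atoms: none
Why: Ullmann-type copper-catalysed diaryl ether coupling in the CuI/picolinic acid/K3PO4 system is suited to ortho-substituted aryl bromides and should leave the two non-enolisable aryl aldehydes untouched, the bromine-bearing carbon being the only site able to couple.

Step 3
Reactants: 5 6-bromohexan-1-ol
Product: 6 (6-hydroxyhexyl)triphenylphosphonium bromide
Conditions: PPh3, MeCN, reflux
Reagents that add atoms: triphenylphosphine, c1ccc(cc1)P(c1ccccc1)c1ccccc1
Why: SN2 quaternisation of PPh3 by the primary bromide should give the salt directly, the free hydroxyl being a far weaker nucleophile than phosphorus.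

Step 4
Reactants: 4 3-(3-formyl-5-methoxyphenoxy)-2,5-dimethoxybenzaldehyde; 6 (6-hydroxyhexyl)triphenylphosphonium bromide
Product: 8 bis(7-hydroxyhept-1-enyl) diaryl ether (Z,Z drawn), via sodium alkoxide ylide 7 (not isolated)
Conditions: 6 (2.6 equiv), NaHMDS (5.2 equiv), THF, 0 °C; then 4, −78 °C → rt; then H2O
Reagents that add atoms: none
Why: A twofold Wittig olefination with the non-stabilised ylide, in which the second equivalent of base per salt holds the hydroxyl as its alkoxide, should convert both aldehydes, and the mainly Z geometry expected is erased in step 5.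

Step 5
Reactants: 8 bis(7-hydroxyhept-1-enyl) diaryl ether
Product: 9 7-[3-[3-(7-hydroxyheptyl)-5-methoxyphenoxy]-2,5-dimethoxyphenyl]heptan-1-ol
Conditions: H2 (1 atm), 10% Pd/C, EtOAc, rt
Reagents that add atoms: none
Why: Heterogeneous catalytic hydrogenation should saturate both styrenyl alkenes without touching the aryl ethers or the primary alcohols.

Step 6
Reactants: 9 7-[3-[3-(7-hydroxyheptyl)-5-methoxyphenoxy]-2,5-dimethoxyphenyl]heptan-1-ol
Product: 10 1-(7-bromoheptyl)-3-[3-(7-bromoheptyl)-5-methoxyphenoxy]-2,5-dimethoxybenzene
Conditions: CBr4, PPh3, CH2Cl2, 0 °C → rt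
Reagents that add atoms: tetrabromomethane, BrC(Br)(Br)Br
Why: The Appel reaction (SN2 displacement of the alkoxyphosphonium group by bromide) should convert both unhindered primary alcohols under neutral conditions that the electron-rich arenes tolerate.

Step 7
Reactants: 10 1-(7-bromoheptyl)-3-[3-(7-bromoheptyl)-5-methoxyphenoxy]-2,5-dimethoxybenzene; 11 sodium sulfide (used as the nonahydrate)
Product: 14 macrocyclic thioether (22-membered ring), via ring A side bromo thiolate 12 (not isolated), via ring B side bromo thiolate 13 (not isolated)
Conditions: EtOH/THF/H2O, reflux, high dilution (both reactants added slowly over 12 h), Ar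
Reagents that add atoms: none
Why: A twofold SN2 thioetherification, first intermolecular to thiolate 12 or 13 and then intramolecular, should close the 22-membered ring under high dilution because the soft thiolate meets only an unhindered primary bromide and no other electrophile.

Step 8
Reactants: 14 macrocyclic thioether (22-membered ring)
Product: 16 macrocyclic sulfone (22-membered ring), via macrocyclic sulfoxide 15 (not isolated)
Conditions: mCPBA (2.2 equiv), NaHCO3, CH2Cl2, 0 °C → rt
Reagents that add atoms: 3-chloroperoxybenzoic acid, OOC(=O)c1cccc(Cl)c1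
Why: Sulfide-to-sulfone oxidation by electrophilic oxygen transfer should stop cleanly at the sulfone, sulfur being far more nucleophilic than the methoxyarenes at 0 °C.

Step 9
Reactants: 16 macrocyclic sulfone (22-membered ring)
Product: 20 macrocyclic C7=C8 alkene (21-membered ring; E drawn), via ring B side α-bromo sulfone 17 (not isolated), via ring A side α-bromo sulfone 18 (not isolated), via episulfone 19 (not isolated)
Conditions: CBr2F2, KOH/Al2O3, t-BuOH/CH2Cl2, 0 °C → rt
Reagents that add atoms: none
Why: KOH on alumina should remove an α-proton of sulfone 16, and the carbanion takes bromine from CBr2F2 to give α-bromo sulfone 17 or 18, which converge. A second deprotonation at the α' carbon and 1,3-displacement of bromide close episulfone 19, which loses SO2 cheletropically to leave the C7=C8 alkene. The closest known reaction is the one-flask Ramberg–Bäcklund rearrangement in Chan's variant, established for di-primary dialkyl sulfones and for the contraction of macrocyclic sulfones to cyclophane alkenes. The 21-membered carbocycle is formed by contraction of the 22-membered ring already in place and not by a new macrocyclisation, the only closure in the step being the 3-exo-tet formation of the thiirane dioxide. No stereocenter is formed, and the E or Z geometry is of no consequence because step 10 removes the alkene. The step needs monohalogenation at the sulfone α-carbons only, which the substrate secures because these are its only acidic C–H bonds (benzylic and methoxy C–H are far less acidic and no free hydroxyl is present) and because the bromo sulfone should close faster than it is brominated again under these heterogeneous conditions.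

Step 10
Reactants: 20 macrocyclic C7=C8 alkene (21-membered ring)
Product: 21 tri-O-methyl ether of the target (saturated 21-membered ring)
Conditions: H2 (1 atm), 10% Pd/C, EtOAc, rt
Reagents that add atoms: none
Why: Catalytic hydrogenation of the isolated 1,2-disubstituted alkene should proceed for either geometric isomer and leave the aryl ethers intact.

Step 11
Reactants: 21 tri-O-methyl ether of the target (saturated 21-membered ring)
Product: 22 CNP0393720.0 (target)
Conditions: BBr3 (6 equiv), CH2Cl2, −78 °C → rt; then H2O, work-up under Ar
Reagents that add atoms: none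
Why: Lewis acid cleavage of the three aryl methyl ethers by BBr3 (bromide attacks the methyl group of the boron-complexed ether) should free the phenols while the diaryl ether C–O bonds stay intact, and the air-sensitive hydroquinone ring B is kept under argon.

**Compound list**

1 | 3-bromo-2-hydroxy-5-methoxybenzaldehyde | COc1cc(Br)c(O)c(C=O)c1 | starting material
2 | 3-bromo-2,5-dimethoxybenzaldehyde | COc1cc(Br)c(OC)c(C=O)c1 | intermediate
3 | 3-hydroxy-5-methoxybenzaldehyde | COc1cc(O)cc(C=O)c1 | starting material
4 | 3-(3-formyl-5-methoxyphenoxy)-2,5-dimethoxybenzaldehyde | COc1cc(C=O)cc(c1)Oc1cc(OC)cc(C=O)c1OC | intermediate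
5 | 6-bromohexan-1-ol | OCCCCCCBr | starting material
6 | (6-hydroxyhexyl)triphenylphosphonium bromide | [Br-].OCCCCCC[P+](c1ccccc1)(c1ccccc1)c1ccccc1 | intermediate
7 | sodium 6-(triphenylphosphoranylidene)hexan-1-olate (alkoxide ylide, not isolated) | [Na+].[O-]CCCCCC=P(c1ccccc1)(c1ccccc1)c1ccccc1 | intermediate
8 | (6Z)-7-[3-[3-[(1Z)-7-hydroxyhept-1-enyl]-5-methoxyphenoxy]-2,5-dimethoxyphenyl]hept-6-en-1-ol (Z,Z drawn; geometric mixture acceptable) | COc1cc(/C=C\CCCCCO)cc(c1)Oc1cc(OC)cc(/C=C\CCCCCO)c1OC | intermediate
9 | 7-[3-[3-(7-hydroxyheptyl)-5-methoxyphenoxy]-2,5-dimethoxyphenyl]heptan-1-ol | COc1cc(CCCCCCCO)cc(c1)Oc1cc(OC)cc(CCCCCCCO)c1OC | intermediate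
10 | 1-(7-bromoheptyl)-3-[3-(7-bromoheptyl)-5-methoxyphenoxy]-2,5-dimethoxybenzene | COc1cc(CCCCCCCBr)cc(c1)Oc1cc(OC)cc(CCCCCCCBr)c1OC | intermediate
11 | sodium sulfide | [Na+].[Na+].[S-2] | starting material
12 | ring A side bromo thiolate: sodium 7-[3-[3-(7-bromoheptyl)-2,5-dimethoxyphenoxy]-5-methoxyphenyl]heptane-1-thiolate (not isolated) | [Na+].[S-]CCCCCCCc1cc(OC)cc(c1)Oc1cc(OC)cc(CCCCCCCBr)c1OC | intermediate
13 | ring B side bromo thiolate: sodium 7-[3-[3-(7-bromoheptyl)-5-methoxyphenoxy]-2,5-dimethoxyphenyl]heptane-1-thiolate (not isolated) | [Na+].[S-]CCCCCCCc1cc(OC)cc(c1OC)Oc1cc(OC)cc(CCCCCCCBr)c1 | intermediate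
14 | 22-membered macrocyclic bis(heptyl) thioether of the tri-O-methyl diaryl ether | COc1cc2cc(c1)Oc1cc(OC)cc(c1OC)CCCCCCCSCCCCCCC2 | intermediate
15 | 22-membered macrocyclic sulfoxide (racemic at sulfur, not isolated) | COc1cc2cc(c1)Oc1cc(OC)cc(c1OC)CCCCCCCS(=O)CCCCCCC2 | intermediate
16 | 22-membered macrocyclic bis(heptyl) sulfone of the tri-O-methyl diaryl ether | COc1cc2cc(c1)Oc1cc(OC)cc(c1OC)CCCCCCCS(=O)(=O)CCCCCCC2 | intermediate
17 | ring B side α-bromo sulfone (bromine on C8, racemic, not isolated) | COc1cc2cc(c1)Oc1cc(OC)cc(c1OC)CCCCCCC(Br)S(=O)(=O)CCCCCCC2 | intermediate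
18 | ring A side α-bromo sulfone (bromine on C7, racemic, not isolated) | COc1cc2cc(c1)Oc1cc(OC)cc(c1OC)CCCCCCCS(=O)(=O)C(Br)CCCCCC2 | intermediate
19 | episulfone: thiirane 1,1-dioxide spanning C7 and C8 (cis/trans mixture, not isolated) | COc1cc2cc(c1)Oc1cc(OC)cc(c1OC)CCCCCCC1C(CCCCCC2)S1(=O)=O | intermediate
20 | 21-membered C7=C8 alkene of the tri-O-methyl target (E drawn; Z isomer may accompany it) | COc1cc2cc(c1)Oc1cc(OC)cc(c1OC)CCCCCC/C=C/CCCCCC2 | intermediate
21 | tri-O-methyl ether of the target (saturated 21-membered ring) | COc1cc2cc(c1)Oc1cc(OC)cc(c1OC)CCCCCCCCCCCCCC2 | intermediate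
22 | CNP0393720.0 | Oc1cc2cc(c1)Oc1cc(O)cc(c1O)CCCCCCCCCCCCCC2 | target

**Step count and risk**

Total step count: 11. Longest linear sequence: 10 steps (steps 1, 2 and 4 to 11; step 3 is a one-step side branch).

Steps most likely to fail, riskiest first:

1. Step 9 (Ramberg–Bäcklund contraction). The bromo sulfone may be brominated a second time before it closes, which diverts material to vinyl bromides or alkenesulfonates, or difluorocarbene may add to the new alkene. Fallback: the C7=C8 bond is made by reductive carbonyl coupling instead. Setting out from diol 9, oxidation with Dess–Martin periodinane in CH2Cl2 should give 7-[3-[2,5-dimethoxy-3-(7-oxoheptyl)phenoxy]-5-methoxyphenyl]heptanal F1. Intramolecular McMurry coupling (TiCl3(DME)1.5, Zn–Cu couple, DME, reflux, syringe-pump addition) should then close the 21-membered ring directly as the alkene, coming back to the route at compound 20 before step 10.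

2. Step 7 (sulfide macrocyclisation). Chain growth to oligomeric sulfides may outrun ring closure, because the intermolecular first substitution and the intramolecular second one run at the same concentration. Fallback: the two events are separated. Setting out from dibromide 10, a deficiency of KSAc (0.9 equiv, DMF, rt) should give the ring A side bromo thioacetate F2 and the ring B side bromo thioacetate F3, with unreacted 10 recycled. Slow addition of this mixture to NaOMe in MeOH/THF at high dilution should release thiolates 12 and 13 a little at a time, so that only the unimolecular closure is available, and the route is rejoined at compounds 12 and 13 and hence at thioether 14.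

3. Step 2 (diaryl ether coupling). The electron-rich, ortho-substituted bromide may react slowly at copper, so that hydrodebromination or degradation of the aldehydes in hot base takes over. Fallback: the polarity of ring B is inverted and the ether is made oxidatively at room temperature. Setting out from bromide 2, Miyaura borylation (B2pin2, Pd(dppf)Cl2, KOAc, dioxane, 85 °C) should give 2,5-dimethoxy-3-(4,4,5,5-tetramethyl-1,3,2-dioxaborolan-2-yl)benzaldehyde F4. Cleavage with NaIO4 and NH4OAc in acetone/H2O should give (3-formyl-2,5-dimethoxyphenyl)boronic acid F5. Chan–Lam–Evans coupling of F5 with phenol 3 (Cu(OAc)2, pyridine, 4 Å molecular sieves, CH2Cl2, air, rt) then comes back to the route at dialdehyde 4.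

**Further compounds**

F1 | step 9 | 7-[3-[2,5-dimethoxy-3-(7-oxoheptyl)phenoxy]-5-methoxyphenyl]heptanal | COc1cc(CCCCCCC=O)cc(c1)Oc1cc(OC)cc(CCCCCCC=O)c1OC
F2 | step 7 | S-[7-[3-[3-(7-bromoheptyl)-2,5-dimethoxyphenoxy]-5-methoxyphenyl]heptyl] ethanethioate | CC(=O)SCCCCCCCc1cc(OC)cc(c1)Oc1cc(OC)cc(CCCCCCCBr)c1OC
F3 | step 7 | S-[7-[3-[3-(7-bromoheptyl)-5-methoxyphenoxy]-2,5-dimethoxyphenyl]heptyl] ethanethioate | CC(=O)SCCCCCCCc1cc(OC)cc(c1OC)Oc1cc(OC)cc(CCCCCCCBr)c1
F4 | step 2 | 2,5-dimethoxy-3-(4,4,5,5-tetramethyl-1,3,2-dioxaborolan-2-yl)benzaldehyde | COc1cc(C=O)c(OC)c(c1)B1OC(C)(C)C(C)(C)O1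
F5 | step 2 | (3-formyl-2,5-dimethoxyphenyl)boronic acid | COc1cc(C=O)c(OC)c(c1)B(O)O
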